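**Retrosynthetic overview**

1. Target 26 ← selective C16 formylation ← γ-hydroxy enal by E1cB opening of a 6,7-epoxy-17-al (sets C6–OH and C7=C8) ← side chain by B-alkyl Suzuki–Miyaura coupling (C12–C13) of a C9-vinyl decalin with a (Z)-β-iodo enoate.
2. C9-vinyl/C17-hydroxy decalin ← methylenation of a tricyclic lactol; its γ-lactone (C11 carbonyl on C9, C17–O on C8) is a temporary ring that also holds C9; C6=C7 comes from the C6 ketone via its enol triflate.
3. Key disconnection: ring A by a Lewis-acid-promoted [4+2] cycloaddition of 4-methylpenta-1,3-diene across C5=C10 of a ring-B enone (bonds C1–C10 and C4–C5; quaternary C10 next to the gem-dimethyl C4), then C5 epimerization to the trans-decalin.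
4. Enabling feature: C6 bears oxygen, so at the ketone level C6=O makes C5=C10 of ring B an enone with C10 as β-carbon and C5 as α-carbon; C11 and C17 on the neighbouring C9 and C8 can be tied back as a cis-fused γ-lactone that blocks one face of ring B.
5. Ring order: lactone (from the chiral furanone) → ring B (Diels–Alder, step 2) → ring A (step 4); the lactone is opened in steps 8–9.

Key step: step 4

Remark: labdane numbering is used for positions throughout (C1–C10 decalin, C11–C16 side chain on C9, C17 on C8, C20 on C10); it denotes constitution only, and configurations are given by CIP descriptors and SMILES.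

**Route**

Step 1
Reactants: 1 pentane-2,4-dione
Product: 2 (3Z)-2,4-bis(trimethylsilyloxy)penta-1,3-diene
Conditions: Me3SiOTf (2.2 equiv), Et3N (2.5 equiv), Et2O, 0 °C → rt
Reagents that add atoms: trimethylsilyl trifluoromethanesulfonate, C[Si](C)(C)OS(=O)(=O)C(F)(F)F
Why: Double O-silylation (soft enolization) of the 1,3-diketone should give the 1,3-bis(silyloxy)diene needed as the electron-rich partner of the Diels–Alder reaction in step 2.

Step 2
Reactants: 2 (3Z)-2,4-bis(trimethylsilyloxy)penta-1,3-diene; 3 (5R)-5-{[(1R,2S,5R)-5-methyl-2-(propan-2-yl)cyclohexyl]oxy}furan-2(5H)-one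
Product: 5 (3R,3aR,7aR)-7-methyl-3-{[(1R,2S,5R)-5-methyl-2-(propan-2-yl)cyclohexyl]oxy}-3a,4-dihydro-2-benzofuran-1,5(3H,7aH)-dione, via bis-silyl cycloadduct 4 (not isolated)
Conditions: toluene, 110 °C (sealed tube); then 1 M HCl, THF, 0 °C → rt
Reagents that add atoms: none
Why: In this auxiliary-controlled Diels–Alder reaction the CH2 terminus of the diene should bond to the butenolide β-carbon (future C8) on the face opposite the menthyloxy group, which fixes C8 and C9 in a cis-fused lactone; acid then hydrolyses the silyl enol ether and β-eliminates silanol to give the 3-methylcyclohexenone.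

Step 3
Reactants: 5 (3R,3aR,7aR)-7-methyl-3-{[(1R,2S,5R)-5-methyl-2-(propan-2-yl)cyclohexyl]oxy}-3a,4-dihydro-2-benzofuran-1,5(3H,7aH)-dione
Product: 8 (3aR,7aR)-7-methyl-3a,4-dihydro-2-benzofuran-1,5(3H,7aH)-dione, via lactol acid 6 (not isolated), via hydroxy acid 7 (not isolated)
Conditions: CF3CO2H/H2O (4:1), 40 °C; evaporate; then NaBH(OAc)3, AcOH, THF, rt; 1 M HCl work-up
Reagents that add atoms: water, O
Why: Acid hydrolysis of the acylal should release menthol and the lactol acid, whose open aldehyde form is reduced chemoselectively (NaBH(OAc)3 reduces aldehydes but not the enone), and the hydroxy acid relactonizes to the cis-fused γ-lactone with C8 and C9 untouched.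

Step 4
Reactants: 8 (3aR,7aR)-7-methyl-3a,4-dihydro-2-benzofuran-1,5(3H,7aH)-dione; 9 4-methylpenta-1,3-diene
Product: 10 (3aR,5aS,9aR,9bR)-6,6,9a-trimethyl-3a,4,5a,6,9,9a-hexahydronaphtho[1,2-c]furan-1,5(3H,9bH)-dione (rings A and B cis-fused)
Conditions: 9 (5 equiv), AlBr3/AlMe3 (10:1, 30 mol %), toluene/CH2Cl2, −20 °C → rt
Reagents that add atoms: none
Why: The Lewis acid binds the C6 ketone of 8 and the diene adds across C5=C10 in a normal-demand, strongly asynchronous [4+2] cycloaddition: the unsubstituted terminus of 9 bonds first to the enone β-carbon C10 (developing dimethylallyl cation character) and the CMe2 terminus then closes onto the aluminium enolate carbon C5. The closest known reaction type is the Lewis-acid-promoted Diels–Alder reaction of 3-methylcyclohex-2-enones with 1,3-dienes, which gives angularly methylated octalones, together with the use of 4-methylpenta-1,3-diene toward enals and enones; AlMe3 is there to scavenge protic acid that would isomerize or oligomerize the diene. Ring A is closed as a six-membered ring in the [4+2] mode, suprafacial on both partners, so C1 and C4 enter cis. The quaternary centre C10 should be set by attack on the face of ring B opposite the cis-fused γ-lactone (C11 and C17 both lie on the other face), and C5 follows from the suprafacial addition (cis ring fusion, corrected in step 5). The step needs regioselectivity (C1 to C10, C4 to C5) and π-facial selectivity: the first is secured by the C6 carbonyl (C10 is its β-carbon) and by sterics (the gem-dimethyl terminus avoids the carbon that becomes quaternary), the second by the convex shape of the bicyclic lactone. No endo/exo question arises because each diene terminus carries two like groups.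

Step 5
Reactants: 10 (3aR,5aS,9aR,9bR)-6,6,9a-trimethyl-3a,4,5a,6,9,9a-hexahydronaphtho[1,2-c]furan-1,5(3H,9bH)-dione
Product: 12 (3aR,5aR,9aR,9bR)-6,6,9a-trimethyl-3a,4,5a,6,7,8,9,9a-octahydronaphtho[1,2-c]furan-1,5(3H,9bH)-dione (rings A and B trans-fused), via cis-fused saturated ketone 11 (not isolated)
Conditions: H2 (1 atm), 10% Pd on carbon, EtOAc, rt; filter; then DBU (20 mol %), toluene, 80 °C
Reagents that add atoms: none
Why: Heterogeneous hydrogenation should saturate the C2=C3 bond, and base equilibration through the C6 enolate should epimerize C5 so that H5 stands trans to the C10 methyl (trans-decalin), while C8 and C9 are held by the cis-fused lactone.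

Step 6
Reactants: 12 (3aR,5aR,9aR,9bR)-6,6,9a-trimethyl-3a,4,5a,6,7,8,9,9a-octahydronaphtho[1,2-c]furan-1,5(3H,9bH)-dione
Product: 13 (3aR,5aR,9aR,9bR)-6,6,9a-trimethyl-1-oxo-1,3,3a,5a,6,7,8,9,9a,9b-decahydronaphtho[1,2-c]furan-5-yl trifluoromethanesulfonate
Conditions: KN(SiMe3)2 (1.05 equiv), THF, −78 °C; then N-(5-chloropyridin-2-yl)bis(trifluoromethanesulfonyl)imide, −78 → 0 °C; aq. NH4Cl
Reagents that add atoms: N-(5-chloropyridin-2-yl)bis(trifluoromethanesulfonyl)imide, O=S(=O)(N(c1ccc(Cl)cn1)S(=O)(=O)C(F)(F)F)C(F)(F)F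
Why: Kinetic deprotonation should take the accessible C7 proton (C5–H lies between two quaternary carbons), and O-sulfonylation of the enolate gives the C6=C7 enol triflate.

Step 7
Reactants: 13 (3aR,5aR,9aR,9bR)-6,6,9a-trimethyl-1-oxo-1,3,3a,5a,6,7,8,9,9a,9b-decahydronaphtho[1,2-c]furan-5-yl trifluoromethanesulfonate
Product: 14 (3aR,5aR,9aR,9bR)-6,6,9a-trimethyl-3a,5a,6,7,8,9,9a,9b-octahydronaphtho[1,2-c]furan-1(3H)-one
Conditions: Pd(OAc)2 (5 mol %), PPh3 (10 mol %), HCO2H (2 equiv), nBu3N (3 equiv), DMF, 60 °C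
Reagents that add atoms: none
Why: Palladium-catalysed formate reduction of the enol triflate (oxidative addition, formate exchange, decarboxylation, reductive elimination) should give the C6=C7 alkene without touching the lactone.

Step 8
Reactants: 14 (3aR,5aR,9aR,9bR)-6,6,9a-trimethyl-3a,5a,6,7,8,9,9a,9b-octahydronaphtho[1,2-c]furan-1(3H)-one
Product: 15 (3aR,5aR,9aR,9bR)-6,6,9a-trimethyl-1,3,3a,5a,6,7,8,9,9a,9b-decahydronaphtho[1,2-c]furan-1-ol (C1 epimers)
Conditions: iBu2AlH (1.1 equiv), CH2Cl2, −78 °C; aq. potassium sodium tartrate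
Reagents that add atoms: none
Why: Partial reduction of the γ-lactone should stop at the tetrahedral aluminium hemiacetal at −78 °C and give the lactol, a masked C11 aldehyde.

Step 9
Reactants: 15 (3aR,5aR,9aR,9bR)-6,6,9a-trimethyl-1,3,3a,5a,6,7,8,9,9a,9b-decahydronaphtho[1,2-c]furan-1-ol
Product: 16 [(1R,2R,4aR,8aS)-1-ethenyl-5,5,8a-trimethyl-1,2,4a,5,6,7,8,8a-octahydronaphthalen-2-yl]methanol
Conditions: Ph3PCH3Br (3 equiv), KOtBu (2.9 equiv), THF, 0 → 40 °C
Reagents that add atoms: methyltriphenylphosphonium bromide, C[P+](c1ccccc1)(c1ccccc1)c1ccccc1.[Br-]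
Why: Wittig methylenation of the open hydroxy aldehyde form of the lactol should turn C11 into the vinyl group on C9 and free the C17 hydroxymethyl group.

Step 10
Reactants: 17 methyl 4-hydroxybut-2-ynoate
Product: 18 methyl (2Z)-4-hydroxy-3-iodobut-2-enoate
Conditions: NaI (1.5 equiv), AcOH, 70 °C
Reagents that add atoms: sodium iodide, [Na+].[I-]
Why: Conjugate hydroiodination of the ynoate is an anti addition, so iodine should end cis to the ester (Z), the geometry that the C12–C13 coupling has to transfer.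

Step 11
Reactants: 18 methyl (2Z)-4-hydroxy-3-iodobut-2-enoate
Product: 19 methyl (2Z)-4-{[tert-butyl(dimethyl)silyl]oxy}-3-iodobut-2-enoate
Conditions: tBuMe2SiCl, imidazole, CH2Cl2, 0 °C → rt
Reagents that add atoms: tert-butyl(chloro)dimethylsilane, CC(C)(C)[Si](C)(C)Cl
Why: Standard silylation protects the C16 hydroxyl for the basic coupling step.

Step 12
Reactants: 16 [(1R,2R,4aR,8aS)-1-ethenyl-5,5,8a-trimethyl-1,2,4a,5,6,7,8,8a-octahydronaphthalen-2-yl]methanol; 19 methyl (2Z)-4-{[tert-butyl(dimethyl)silyl]oxy}-3-iodobut-2-enoate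
Product: 21 methyl (13E)-16-{[tert-butyl(dimethyl)silyl]oxy}-17-hydroxylabda-6,13-dien-15-oate of configuration (5R,8R,9R,10S), via alkylborane 20 (not isolated)
Conditions: 9-BBN-H (2.3 equiv), THF, 0 °C → rt; then 19, Pd(dppf)Cl2 (5 mol %), AsPh3 (5 mol %), Cs2CO3 (3 equiv), DMF/H2O, rt → 45 °C
Reagents that add atoms: none
Why: 9-BBN should hydroborate only the terminal vinyl group (anti-Markovnikov; the hindered ring alkene is left), and the B-alkyl Suzuki–Miyaura coupling with the vinyl iodide proceeds with retention, so C12 ends cis to the ester and the (13E)-enoate is formed.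

Step 13
Reactants: 21 methyl (13E)-16-{[tert-butyl(dimethyl)silyl]oxy}-17-hydroxylabda-6,13-dien-15-oate
Product: 22 methyl (13E)-16-{[tert-butyl(dimethyl)silyl]oxy}-6,7-epoxy-17-hydroxylabd-13-en-15-oate of configuration (5R,6S,7R,8R,9R,10S)
Conditions: mCPBA (1.2 equiv), NaHCO3, CH2Cl2, 0 °C
Reagents that add atoms: 3-chloroperoxybenzoic acid, O=C(OO)c1cccc(Cl)c1
Why: The peracid should epoxidize the only electron-rich alkene (the enoate is inert) from the face of ring B opposite the axial C10 methyl and the C17 group, which places the C6–O bond as in the target.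

Step 14
Reactants: 22 methyl (13E)-16-{[tert-butyl(dimethyl)silyl]oxy}-6,7-epoxy-17-hydroxylabd-13-en-15-oate
Product: 24 methyl (13E)-16-{[tert-butyl(dimethyl)silyl]oxy}-6-hydroxy-17-oxolabda-7,13-dien-15-oate of configuration (5R,6R,9S,10S), via epoxy aldehyde 23 (not isolated)
Conditions: Dess–Martin periodinane, NaHCO3, CH2Cl2, 0 °C → rt; then Et3N (0.5 equiv), rt
Reagents that add atoms: none
Why: Dess–Martin oxidation should give the β,γ-epoxy aldehyde, and amine-induced E1cB opening of the epoxide (enolization at C8, cleavage of the C7–O bond) delivers the γ-hydroxy enal with C7=C8 in place and the oxygen kept on C6 with its configuration.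

Step 15
Reactants: 24 methyl (13E)-16-{[tert-butyl(dimethyl)silyl]oxy}-6-hydroxy-17-oxolabda-7,13-dien-15-oate
Product: 25 methyl (13E)-6,16-dihydroxy-17-oxolabda-7,13-dien-15-oate of configuration (5R,6R,9S,10S)
Conditions: HF·pyridine, pyridine, THF, 0 °C → rt
Reagents that add atoms: none
Why: Buffered fluoride desilylation should free the primary C16 alcohol without affecting the enal, the enoate or the allylic alcohol.

Step 16
Reactants: 25 methyl (13E)-6,16-dihydroxy-17-oxolabda-7,13-dien-15-oate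
Product: 26 methyl (13E)-16-(formyloxy)-6-hydroxy-17-oxolabda-7,13-dien-15-oate of configuration (5R,6R,9S,10S) (CNP0134813.1)
Conditions: AcOCHO (1.1 equiv), pyridine, CH2Cl2, −40 → −20 °C
Reagents that add atoms: acetic formic anhydride, CC(=O)OC=O
Why: Mixed-anhydride formylation should acylate the unhindered primary allylic C16 hydroxyl much faster than the secondary C6 hydroxyl, which is flanked by C5 and the C4 gem-dimethyl group.

**Compound list**

1 | pentane-2,4-dione | CC(=O)CC(C)=O | starting material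
2 | (3Z)-2,4-bis(trimethylsilyloxy)penta-1,3-diene | C=C(O[Si](C)(C)C)/C=C(/C)O[Si](C)(C)C | intermediate
3 | (5R)-5-{[(1R,2S,5R)-5-methyl-2-(propan-2-yl)cyclohexyl]oxy}furan-2(5H)-one | O=C1C=C[C@H](O[C@@H]2C[C@H](C)CC[C@H]2C(C)C)O1 | starting material
4 | bis-silyl cycloadduct, (3R,3aR,7aR)-7-methyl-3-(menthyloxy)-5,7-bis(trimethylsilyloxy)-3a,4,7,7a-tetrahydro-2-benzofuran-1(3H)-one, C7 epimers, formed in the flask in step 2 | CC1(O[Si](C)(C)C)C=C(O[Si](C)(C)C)C[C@H]2[C@H](O[C@@H]3C[C@H](C)CC[C@H]3C(C)C)OC(=O)[C@@H]12 | intermediate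
5 | (3R,3aR,7aR)-7-methyl-3-{[(1R,2S,5R)-5-methyl-2-(propan-2-yl)cyclohexyl]oxy}-3a,4-dihydro-2-benzofuran-1,5(3H,7aH)-dione | CC1=CC(=O)C[C@H]2[C@H](O[C@@H]3C[C@H](C)CC[C@H]3C(C)C)OC(=O)[C@@H]12 | intermediate
6 | lactol acid, (3aR,7aR)-3-hydroxy-7-methyl-3a,4-dihydro-2-benzofuran-1,5(3H,7aH)-dione, C3 epimers, formed in the flask in step 3 | CC1=CC(=O)C[C@H]2C(O)OC(=O)[C@@H]12 | intermediate
7 | hydroxy acid, (1R,6R)-6-(hydroxymethyl)-2-methyl-4-oxocyclohex-2-ene-1-carboxylic acid, formed in the flask in step 3 | CC1=CC(=O)C[C@@H](CO)[C@H]1C(=O)O | intermediate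
8 | (3aR,7aR)-7-methyl-3a,4-dihydro-2-benzofuran-1,5(3H,7aH)-dione | CC1=CC(=O)C[C@H]2COC(=O)[C@@H]12 | intermediate
9 | 4-methylpenta-1,3-diene | C=CC=C(C)C | starting material
10 | (3aR,5aS,9aR,9bR)-6,6,9a-trimethyl-3a,4,5a,6,9,9a-hexahydronaphtho[1,2-c]furan-1,5(3H,9bH)-dione, H5 cis to the C10 methyl | C[C@@]12CC=CC(C)(C)[C@@H]1C(=O)C[C@H]3COC(=O)[C@@H]23 | intermediate
11 | cis-fused saturated ketone, (3aR,5aS,9aR,9bR)-6,6,9a-trimethyl-3a,4,5a,6,7,8,9,9a-octahydronaphtho[1,2-c]furan-1,5(3H,9bH)-dione, formed in the flask in step 5 | C[C@@]12CCCC(C)(C)[C@@H]1C(=O)C[C@H]3COC(=O)[C@@H]23 | intermediate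
12 | (3aR,5aR,9aR,9bR)-6,6,9a-trimethyl-3a,4,5a,6,7,8,9,9a-octahydronaphtho[1,2-c]furan-1,5(3H,9bH)-dione, H5 trans to the C10 methyl | C[C@@]12CCCC(C)(C)[C@H]1C(=O)C[C@H]3COC(=O)[C@@H]23 | intermediate
13 | (3aR,5aR,9aR,9bR)-6,6,9a-trimethyl-1-oxo-1,3,3a,5a,6,7,8,9,9a,9b-decahydronaphtho[1,2-c]furan-5-yl trifluoromethanesulfonate | C[C@@]12CCCC(C)(C)[C@H]1C(OS(=O)(=O)C(F)(F)F)=C[C@H]3COC(=O)[C@@H]23 | intermediate
14 | (3aR,5aR,9aR,9bR)-6,6,9a-trimethyl-3a,5a,6,7,8,9,9a,9b-octahydronaphtho[1,2-c]furan-1(3H)-one | C[C@@]12CCCC(C)(C)[C@H]1C=C[C@H]3COC(=O)[C@@H]23 | intermediate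
15 | (3aR,5aR,9aR,9bR)-6,6,9a-trimethyl-1,3,3a,5a,6,7,8,9,9a,9b-decahydronaphtho[1,2-c]furan-1-ol, C1 epimers | C[C@@]12CCCC(C)(C)[C@H]1C=C[C@H]3COC(O)[C@@H]23 | intermediate
16 | [(1R,2R,4aR,8aS)-1-ethenyl-5,5,8a-trimethyl-1,2,4a,5,6,7,8,8a-octahydronaphthalen-2-yl]methanol | C[C@@]12CCCC(C)(C)[C@H]1C=C[C@@H](CO)[C@H]2C=C | intermediate
17 | methyl 4-hydroxybut-2-ynoate | COC(=O)C#CCO | starting material
18 | methyl (2Z)-4-hydroxy-3-iodobut-2-enoate | COC(=O)/C=C(\I)CO | intermediate
19 | methyl (2Z)-4-{[tert-butyl(dimethyl)silyl]oxy}-3-iodobut-2-enoate | COC(=O)/C=C(\I)CO[Si](C)(C)C(C)(C)C | intermediate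
20 | alkylborane, 9-{2-[(1R,2R,4aR,8aS)-2-{[(9-borabicyclo[3.3.1]nonan-9-yl)oxy]methyl}-5,5,8a-trimethyl-1,2,4a,5,6,7,8,8a-octahydronaphthalen-1-yl]ethyl}-9-borabicyclo[3.3.1]nonane, formed in the flask in step 12 | C[C@@]12CCCC(C)(C)[C@H]1C=C[C@@H](COB3C4CCCC3CCC4)[C@H]2CCB5C6CCCC5CCC6 | intermediate
21 | methyl (13E)-16-{[tert-butyl(dimethyl)silyl]oxy}-17-hydroxylabda-6,13-dien-15-oate, (5R,8R,9R,10S) | COC(=O)/C=C(\CC[C@@H]1[C@H](CO)C=C[C@@H]2C(C)(C)CCC[C@@]12C)CO[Si](C)(C)C(C)(C)C | intermediate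
22 | methyl (13E)-16-{[tert-butyl(dimethyl)silyl]oxy}-6,7-epoxy-17-hydroxylabd-13-en-15-oate, (5R,6S,7R,8R,9R,10S), epoxide oxygen trans to the C10 methyl | COC(=O)/C=C(\CC[C@@H]1[C@H](CO)[C@H]3O[C@H]3[C@@H]2C(C)(C)CCC[C@@]12C)CO[Si](C)(C)C(C)(C)C | intermediate
23 | epoxy aldehyde, methyl (13E)-16-{[tert-butyl(dimethyl)silyl]oxy}-6,7-epoxy-17-oxolabd-13-en-15-oate, (5R,6S,7R,8S,9R,10S), formed in the flask in step 14 | COC(=O)/C=C(\CC[C@@H]1[C@H](C=O)[C@H]3O[C@H]3[C@@H]2C(C)(C)CCC[C@@]12C)CO[Si](C)(C)C(C)(C)C | intermediate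
24 | methyl (13E)-16-{[tert-butyl(dimethyl)silyl]oxy}-6-hydroxy-17-oxolabda-7,13-dien-15-oate, (5R,6R,9S,10S) | COC(=O)/C=C(\CC[C@@H]1C(C=O)=C[C@@H](O)[C@@H]2C(C)(C)CCC[C@@]12C)CO[Si](C)(C)C(C)(C)C | intermediate
25 | methyl (13E)-6,16-dihydroxy-17-oxolabda-7,13-dien-15-oate, (5R,6R,9S,10S) | COC(=O)/C=C(\CC[C@@H]1C(C=O)=C[C@@H](O)[C@@H]2C(C)(C)CCC[C@@]12C)CO | intermediate
26 | methyl (13E)-16-(formyloxy)-6-hydroxy-17-oxolabda-7,13-dien-15-oate, (5R,6R,9S,10S), CNP0134813.1 | COC(=O)/C=C(\CC[C@@H]1C(C=O)=C[C@@H](O)[C@@H]2C(C)(C)CCC[C@@]12C)COC=O | target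

**Step count and risks**

Total step count: 16. Longest linear sequence: 14 steps (steps 1–9 and 12–16); steps 10–11 make the coupling partner 19.

The three steps most likely to fail:

- Step 4. The cycloaddition may be slow at a β,β-disubstituted enone with a diene that resists the s-cis conformation, and the Lewis acid may oligomerize or isomerize the diene. The fallback sets out from 8 and comes back at 11. Copper-catalysed conjugate addition of (4-chloro-4-methylpentyl)magnesium bromide (CuBr·SMe2, Me3SiCl, THF, −78 °C) to 8, anti to the lactone and with in situ silylation, should give the silyl enol ether (3aR,7R,7aR)-7-(4-chloro-4-methylpentyl)-7-methyl-5-(trimethylsilyloxy)-3a,4,7,7a-tetrahydro-2-benzofuran-1(3H)-one F1. TiCl4 in CH2Cl2 at −78 → −40 °C then ionizes the tertiary chloride, and the silyl enol ether carbon C5 is alkylated intramolecularly (Lewis-acid-mediated α-tert-alkylation of a silyl enol ether). This closes ring A in two operations and gives the cis-fused ketone 11, which enters the base stage of step 5.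

- Step 5. Epimerization at the ring fusion may stay incomplete, because in the trans isomer C17 is axial and syn to the C10 methyl, so the cis/trans equilibrium may not lie far on the trans side. The fallback sets out from 11 and comes back at 12, and replaces thermodynamic control by kinetic protonation. Bromination of 11 (pyridinium tribromide, AcOH; acid-catalysed enolization toward the more substituted α-carbon) should give the bromo ketone (3aR,9aS,9bR)-5a-bromo-6,6,9a-trimethyl-3a,4,5a,6,7,8,9,9a-octahydronaphtho[1,2-c]furan-1,5(3H,9bH)-dione F2. Zinc dust in AcOH at 0 °C then generates the C5=C6 zinc enolate regiospecifically, and axial protonation on the face opposite the C10 methyl should give 12.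

- Step 2. The diene may react sluggishly because its Z-silyloxy group disfavours the s-cis conformation, and silyl groups may be lost at 110 °C before cycloaddition. The fallback sets out from 3 and comes back at 5. Commercial (3E)-pent-3-en-2-one is silylated (Me3SiOTf, Et3N, Et2O, 0 °C) to (3E)-2-(trimethylsilyloxy)penta-1,3-diene F3. Its Diels–Alder reaction with 3 (toluene, 110 °C; same regiochemical and facial control) should give the silyl enol ether (3R,3aR,7aS)-7-methyl-3-{[(1R,2S,5R)-5-methyl-2-(propan-2-yl)cyclohexyl]oxy}-5-(trimethylsilyloxy)-3a,4,7,7a-tetrahydro-2-benzofuran-1(3H)-one F4 (C7 epimers). Saegusa–Ito oxidation (Pd(OAc)2, MeCN, rt) then introduces the C5=C10 double bond and gives 5.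

Further compounds
F1 | step 4 | (3aR,7R,7aR)-7-(4-chloro-4-methylpentyl)-7-methyl-5-(trimethylsilyloxy)-3a,4,7,7a-tetrahydro-2-benzofuran-1(3H)-one | CC(C)(Cl)CCC[C@]1(C)C=C(O[Si](C)(C)C)C[C@H]2COC(=O)[C@@H]12
F2 | step 5 | (3aR,9aS,9bR)-5a-bromo-6,6,9a-trimethyl-3a,4,5a,6,7,8,9,9a-octahydronaphtho[1,2-c]furan-1,5(3H,9bH)-dione, C5a not defined | C[C@@]12CCCC(C)(C)C1(Br)C(=O)C[C@H]3COC(=O)[C@@H]23
F3 | step 2 | (3E)-2-(trimethylsilyloxy)penta-1,3-diene | C=C(O[Si](C)(C)C)/C=C/C
F4 | step 2 | (3R,3aR,7aS)-7-methyl-3-{[(1R,2S,5R)-5-methyl-2-(propan-2-yl)cyclohexyl]oxy}-5-(trimethylsilyloxy)-3a,4,7,7a-tetrahydro-2-benzofuran-1(3H)-one, C7 epimers | CC1C=C(O[Si](C)(C)C)C[C@H]2[C@H](O[C@@H]3C[C@H](C)CC[C@H]3C(C)C)OC(=O)[C@@H]12
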